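## Analysis of the target

The target is an achiral diaryl ether with no stereocentres. Ring A is a pentyl-substituted 1,3-dihydroxybenzene: A1 carries the ether oxygen, A2 an OH, A3 an H, A4 an OH, A5 an H and A6 the pentyl chain. Ring B is a benzoic acid: B1 carries CO2H, B2 the ether oxygen, B3 an H, B4 the OMe, B5 an H and B6 the pentanoyl group. The ether oxygen therefore sits on A1, which is flanked on both sides (A2–OH and A6–pentyl), and on B2, which is next to the carboxyl at B1. Ring A is 1,2,4-trioxygenated, and only the oxygen on A1, the most hindered of the three, is arylated. Ring B has three contiguous substituents (B2–O, B1–CO2H, B6–acyl), and its methyl ether must survive, so a global demethylation at the end is excluded. The 2-acylbenzoic acid is a pseudo-acid in equilibrium with its lactol, and it is an electrophile towards enolates and, under strong acid, towards phenols. The free 1,3-diol of ring A is electron-rich and sensitive to oxidants and electrophiles. The hard part is the O–A1 bond together with the regiodefined oxygen pattern of ring A.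

The feature the route uses is this: A2 and A4 are meta to each other, so ring A is the aromatised form of a cyclohexane-1,3-dione. In that dione, A1 is the α-carbon of the A2 carbonyl and A6 is β to the A4 carbonyl. The ether oxygen can then be attached to A1 while A1 is still a primary sp3 carbon.

## Retrosynthetic reasoning

14 back to 13. Only functional groups are changed: the C–N bond of a diethylamide at B1 and the two O–Si bonds on A2 and A4. The carboxyl is unmasked last because a tertiary amide is inert to enolates, directs the metalation of step 5, and is hydrolysed with help from the B6 ketone. One acid treatment has to free both phenols and the acid.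

13 back to 10 and 11. The B6–C(acyl) bond is cut. B6 is the only position ortho to the amide, so a directed ortho-metalation can place the pentanoyl group there. The cut is made this late so that no second enolisable ketone is present during the ring construction and the oxidation.

10 back to 8. No skeletal bond is cut; ring A is traced back to the cyclohexane-1,3-dione 8, two hydrogens richer. The forward step turns the two carbonyl oxygens into silyl ethers (9) and dehydrogenates, so aromatisation and phenol protection coincide.

8 back to 5 and 6 (key disconnection). Bonds A1–A6 and A3–A4 are cut. This splits ring A into a three-carbon ketone unit (A1, A2, A3, already carrying the ether oxygen on A1) and the first three carbons of the unsaturated ester 6 (A4, A5, A6, with the pentyl chain on A6). The cut is made here because it removes the need to form the hindered O–A1 bond on an arene, and because the oxygen pattern of ring A follows from the connectivity of the two pieces. The forward reaction must add the α-aryloxy carbon of 5 to C3 of 6 and then close the ring from the methyl group onto the ester.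

5 back to 3 and 4. The O–A1 bond is cut, which in the forward direction is an SN2 reaction of a phenoxide at a primary α-chloro ketone carbon. This is the bond the textbook route would make by arene cross-coupling.

3 back to 1. The amide C–N bond is cut; 1 already has the B1 carboxyl, the B2 oxygen and the B4 methyl ether in place, and the forward reaction passes through acid chloride 2.

## Alternatives that were turned down

Alternative 1: the textbook disconnection of the O–B2 bond between two intact arenes. The forward key step would be a copper-catalysed Ullmann coupling of 2,4-bis(benzyloxy)-6-pentylphenol A1 with methyl 2-bromo-4-methoxy-6-pentanoylbenzoate A2 to the diaryl ether A3, followed by hydrogenolysis and saponification. It was turned down because the phenol oxygen of A1 is flanked by two ortho substituents and the bromide of A2 is next to an ester. Such couplings are slow, and reduction of the halide and ester cleavage compete under the forcing conditions. A1 also needs its own sequence (double O-benzylation, formylation, Dakin oxidation) and A2 needs three or four steps. The count comes to about nine steps, with the hardest bond made last.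

Alternative 2: the biomimetic disconnection. The target is the hydrolysed lactone of the depsidone A5, which would come from the depside A4 by intramolecular oxidative C–O coupling (phenol oxygen of ring B to A1, para to the free OH of ring A), closing the seven-membered dioxepinone ring; saponification of A5 would give 14. It was turned down for three reasons. The product ring A in A5 is a hydroquinone monoether and is oxidised more easily than the starting phenol in A4, so over-oxidation to a quinone is expected. The oxidised ring A is reactive at two ortho positions and one para position, and without an enzyme nothing directs the reaction to A1. Making A4 means esterifying a 2-acylbenzoic acid, which tends to react through its lactol form and give pseudo-esters. That leaves two uncertain steps in place of one.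

Alternative 3: a Danheiser benzannulation that builds ring A from the cyclobutenone A6 and the siloxyalkyne A8, joining A2–A3 and A4–A5 and giving the monosilylated diaryl ether A7 with all four substituents of ring A in place. The benzannulation itself fits the substitution pattern well. It was turned down because A6 is not accessible in few steps: the [2+2] cycloaddition of an aryloxy-substituted ketene to an unactivated terminal alkyne is not a workable reaction, and routes through a dichlorocyclobutenone and later substitution are long and of uncertain regiochemistry. The precursor would cost more than the key step gains.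

Key step: step 3

Remark on the chemistry: the target is drawn as the open keto acid; it is expected to equilibrate with its lactol tautomer (3-butyl-3-hydroxyphthalide form), and the open form is listed as 14. N-Methoxy-N-methylpentanamide (11) is taken as purchasable.

## Route

Step 1
Reactants: 1 2-hydroxy-4-methoxybenzoic acid
Product: 3 N,N-diethyl-2-hydroxy-4-methoxybenzamide, via acid chloride 2 (not isolated)
Conditions: SOCl2, cat. DMF, toluene, 50 °C; evaporate; Et2NH (3 equiv), CH2Cl2, 0 °C to rt
Reagents that add atoms: diethylamine, CCNCC; thionyl chloride, O=S(Cl)Cl (chlorine of 2)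
Why: Acid chloride formation and amidation; the hydrogen-bonded salicyloyl chloride should react with the amine faster than with its own phenol, and any O-acylated or O-sulfinylated phenol is cleaved by the excess amine. The tertiary amide is chosen because it is inert to enolates and is the directing group of step 5.

Step 2
Reactants: 3 N,N-diethyl-2-hydroxy-4-methoxybenzamide; 4 chloroacetone
Product: 5 N,N-diethyl-4-methoxy-2-(2-oxopropoxy)benzamide
Conditions: K2CO3, DMF, 60 °C
Reagents that add atoms: none
Why: Williamson ether synthesis, an SN2 displacement on an α-chloro ketone by the phenoxide; it forms the future diaryl ether bond O–A1 at a primary sp3 carbon instead of at a hindered arene.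

Step 3
Reactants: 5 N,N-diethyl-4-methoxy-2-(2-oxopropoxy)benzamide; 6 methyl (E)-oct-2-enoate
Product: 8 N,N-diethyl-2-[(2,4-dioxo-6-pentylcyclohexyl)oxy]-4-methoxybenzamide, via keto ester 7 (not isolated)
Conditions: KOtBu (2.2 equiv), THF, −10 °C to rt, slow addition of 6; then 1 M HCl
Reagents that add atoms: none
Why: This is a consecutive Michael–Claisen annulation. KOtBu equilibrates the enolates of 5; the enolate on the OCH2 carbon is the more stable one, because the aryloxy group makes that carbon markedly more acidic than the methyl group, and as in Michael reactions of unsymmetrical ketones under equilibrating base it should add to C3 of 6, forming the A1–A6 bond and keto ester 7. Proton transfer then gives the methyl-ketone enolate of 7, which attacks the ester carbonyl in a 6-(enolexo)-exo-trig Claisen closure (bond A3–A4) with loss of methoxide; the other α-carbon of 7 could only close a four-membered ring, so there is one mode of closure. The 1,3-dione is deprotonated as it forms, which makes the closure irreversible and draws the reversible Michael equilibria towards 8. The closest known reaction type is the base-mediated Michael–Claisen condensation of acetone or a substituted acetone with an α,β-unsaturated ester to a cyclohexane-1,3-dione, where the Michael step occurs at the more substituted α-carbon and the Claisen step from the methyl group. The selectivity needed is the choice between the two α-carbons of 5 in the Michael step; the acidifying aryloxy group and the equilibrating conditions should secure it. The two new stereocentres (A1 and A6) are not controlled and need not be, because both become sp2 carbons in step 4. The ortho amide should not acylate the enolate, since diethylamide is a poor leaving group and the amide is twisted out of the ring plane.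

Step 4
Reactants: 8 N,N-diethyl-2-[(2,4-dioxo-6-pentylcyclohexyl)oxy]-4-methoxybenzamide
Product: 10 N,N-diethyl-2-[2,4-bis(tert-butyldimethylsilyloxy)-6-pentylphenoxy]-4-methoxybenzamide, via bis(silyl) dienol ether 9 (not isolated)
Conditions: TBSOTf (2.4 equiv), Et3N (3 equiv), CH2Cl2, 0 °C to rt; evaporate, take up in pentane, filter; DDQ (1.1 equiv), toluene, 0 °C to rt
Reagents that add atoms: tert-butyldimethylsilyl trifluoromethanesulfonate, CC(C)(C)[Si](C)(C)OS(=O)(=O)C(F)(F)F
Why: Soft enolisation converts the dione into the 1,3-bis(silyloxy)cyclohexa-1,3-diene 9 (or a double-bond isomer); DDQ abstracts an allylic hydride and loss of a proton gives the arene, the known dehydrogenation of silyl dienol ethers to aryl silyl ethers. The oxidation uses no hydrogen or low-valent metal, so the α-aryloxy C–O bond is not at risk, and ring A emerges already protected for step 5.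

Step 5
Reactants: 10 N,N-diethyl-2-[2,4-bis(tert-butyldimethylsilyloxy)-6-pentylphenoxy]-4-methoxybenzamide; 11 N-methoxy-N-methylpentanamide
Product: 13 N,N-diethyl-2-[2,4-bis(tert-butyldimethylsilyloxy)-6-pentylphenoxy]-4-methoxy-6-pentanoylbenzamide, via aryllithium 12 (not isolated)
Conditions: s-BuLi (1.2 equiv), TMEDA (1.2 equiv), THF, −78 °C; 11, −78 to −20 °C; AcOH quench
Reagents that add atoms: sec-butyllithium, [Li]C(C)CC (lithium of 12)
Why: Directed ortho-metalation; the tertiary amide is the strongest director in the molecule and B6 is the only position ortho to it, while the bulky silyl ethers of ring A are poor directors and shield A3. The Weinreb amide gives the ketone through a stable chelated adduct without over-addition.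

Step 6
Reactants: 13 N,N-diethyl-2-[2,4-bis(tert-butyldimethylsilyloxy)-6-pentylphenoxy]-4-methoxy-6-pentanoylbenzamide
Product: 14 2-(2,4-dihydroxy-6-pentylphenoxy)-4-methoxy-6-pentanoylbenzoic acid
Conditions: 6 M aq. HCl/1,4-dioxane (1:1), 100 °C, N2
Reagents that add atoms: water, O
Why: Acid hydrolysis; the aryl silyl ethers are cleaved, and the hindered amide should hydrolyse with neighbouring-group help, the amide oxygen adding to the protonated B6 ketone to give a cyclic imidate that water opens to the lactol and hence the keto acid. The methyl ether and the diaryl ether are stable to aqueous HCl.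

## Compound list

1 | 2-hydroxy-4-methoxybenzoic acid | COc1ccc(C(=O)O)c(O)c1 | starting material
2 | 2-hydroxy-4-methoxybenzoyl chloride (formed and used in situ) | COc1ccc(C(=O)Cl)c(O)c1 | intermediate
3 | N,N-diethyl-2-hydroxy-4-methoxybenzamide | CCN(CC)C(=O)c1ccc(OC)cc1O | intermediate
4 | chloroacetone (1-chloropropan-2-one) | CC(=O)CCl | starting material
5 | N,N-diethyl-4-methoxy-2-(2-oxopropoxy)benzamide | CCN(CC)C(=O)c1ccc(OC)cc1OCC(C)=O | intermediate
6 | methyl (E)-oct-2-enoate | CCCCC/C=C/C(=O)OC | starting material
7 | methyl 3-{1-[2-(diethylcarbamoyl)-5-methoxyphenoxy]-2-oxopropyl}octanoate (mixture of diastereomers, racemic; formed and used in situ) | CCCCCC(CC(=O)OC)C(Oc1cc(OC)ccc1C(=O)N(CC)CC)C(C)=O | intermediate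
8 | N,N-diethyl-2-[(2,4-dioxo-6-pentylcyclohexyl)oxy]-4-methoxybenzamide (mixture of diastereomers, racemic; largely enolised) | CCCCCC1CC(=O)CC(=O)C1Oc1cc(OC)ccc1C(=O)N(CC)CC | intermediate
9 | N,N-diethyl-2-{[2,4-bis(tert-butyldimethylsilyloxy)-6-pentylcyclohexa-1,3-dien-1-yl]oxy}-4-methoxybenzamide (racemic; formed and used in situ) | CCCCCC1CC(O[Si](C)(C)C(C)(C)C)=CC(O[Si](C)(C)C(C)(C)C)=C1Oc1cc(OC)ccc1C(=O)N(CC)CC | intermediate
10 | N,N-diethyl-2-[2,4-bis(tert-butyldimethylsilyloxy)-6-pentylphenoxy]-4-methoxybenzamide | CCCCCc1cc(O[Si](C)(C)C(C)(C)C)cc(O[Si](C)(C)C(C)(C)C)c1Oc1cc(OC)ccc1C(=O)N(CC)CC | intermediate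
11 | N-methoxy-N-methylpentanamide | CCCCC(=O)N(C)OC | starting material
12 | 6-lithio derivative of 10 (formed and used in situ) | CCCCCc1cc(O[Si](C)(C)C(C)(C)C)cc(O[Si](C)(C)C(C)(C)C)c1Oc1cc(OC)cc([Li])c1C(=O)N(CC)CC | intermediate
13 | N,N-diethyl-2-[2,4-bis(tert-butyldimethylsilyloxy)-6-pentylphenoxy]-4-methoxy-6-pentanoylbenzamide | CCCCCc1cc(O[Si](C)(C)C(C)(C)C)cc(O[Si](C)(C)C(C)(C)C)c1Oc1cc(OC)cc(C(=O)CCCC)c1C(=O)N(CC)CC | intermediate
14 | 2-(2,4-dihydroxy-6-pentylphenoxy)-4-methoxy-6-pentanoylbenzoic acid | CCCCCc1cc(O)cc(O)c1Oc1cc(OC)cc(C(=O)CCCC)c1C(=O)O | target

## Step count and risk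

Total step count: 6. Longest linear sequence: 6 steps (1 to 14).

Step 3 (key step) is the least certain. Three things may go wrong:
- The Michael addition may take place from the methyl side of 5, which after Claisen closure would place the aryloxy group between the two carbonyls.
- Conjugate addition to the β-alkyl ester may be slow, while 6 is deconjugated by γ-deprotonation and 5 undergoes self-aldol condensation.
- The enolate may be acylated by the ortho amide.

The fallback replaces the ketone donor by a single-site stabilised donor and the ester acceptor by an enone. Setting out from 3, O-alkylation with dimethyl chloromalonate (K2CO3, acetone) would give dimethyl 2-[2-(diethylcarbamoyl)-5-methoxyphenoxy]propanedioate F1. Classical Michael–Dieckmann condensation of F1 with (E)-non-3-en-2-one (NaOMe, MeOH, reflux) would give methyl 1-[2-(diethylcarbamoyl)-5-methoxyphenoxy]-2,4-dioxo-6-pentylcyclohexane-1-carboxylate F2. Saponification and decarboxylation (aq. NaOH, then acidification and gentle warming) would return to the route at 8.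

Step 4 may fail through incomplete second silylation, through hydrolysis of the dienol ether by the acidic hydroquinone by-product before hydride abstraction, or through oxidation at the benzylic CH2 of the product. The fallback separates aromatisation from protection. Setting out from 8, the classical bromination–dehydrobromination of a cyclohexane-1,3-dione (Br2, 1 equiv, DMF, 0 °C, then heating) would give N,N-diethyl-2-(2,4-dihydroxy-6-pentylphenoxy)-4-methoxybenzamide F3. Silylation (TBSCl, imidazole, DMF) would return to the route at 10.

Step 5 may fail through lithiation at the wrong site (B3, between the two ether oxygens of ring B) or through lateral metalation of the benzylic CH2 of the pentyl chain followed by attack on the amide. The fallback installs the acyl group on the small ring B piece before ring A is built.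
- Setting out from 3, silylation (TIPSCl, imidazole) would give N,N-diethyl-4-methoxy-2-[(triisopropylsilyl)oxy]benzamide F4, in which the bulky silyl ether blocks B3.
- Metalation (s-BuLi, TMEDA, −78 °C), acylation with 11 and desilylation (TBAF, AcOH) would give N,N-diethyl-2-hydroxy-4-methoxy-6-pentanoylbenzamide F5.
- Alkylation with 4 (K2CO3, DMF) would give N,N-diethyl-4-methoxy-2-(2-oxopropoxy)-6-pentanoylbenzamide F6.
- Annulation with 6 as in step 3 would give N,N-diethyl-2-[(2,4-dioxo-6-pentylcyclohexyl)oxy]-4-methoxy-6-pentanoylbenzamide F7.
- Bromination–dehydrobromination (Br2, 1 equiv, DMF) would give N,N-diethyl-2-(2,4-dihydroxy-6-pentylphenoxy)-4-methoxy-6-pentanoylbenzamide F8.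
- Hydrolysis under the conditions of step 6 would come back to the route at 14.

Step 6 may fail through incomplete hydrolysis of the doubly ortho-substituted amide, or through acid-catalysed condensation of the liberated electron-rich ring A with the keto acid (phthalein-type attack on the lactol carbon). The fallback activates the amide by O-alkylation instead of protonation. Setting out from 13, trimethyloxonium tetrafluoroborate (CH2Cl2, rt) would give the O-methyl imidate salt N-{[2-(2,4-bis(tert-butyldimethylsilyloxy)-6-pentylphenoxy)-4-methoxy-6-pentanoylphenyl](methoxy)methylidene}-N-ethylethanaminium tetrafluoroborate F9. Mild aqueous carbonate would hydrolyse it to methyl 2-[2,4-bis(tert-butyldimethylsilyloxy)-6-pentylphenoxy]-4-methoxy-6-pentanoylbenzoate F10. LiOH in THF/MeOH/water would saponify the ester, with help from the neighbouring ketone, and cleave the aryl silyl ethers; acidification would return to the route at 14.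

## Further compounds

F1 | step 3 | dimethyl 2-[2-(diethylcarbamoyl)-5-methoxyphenoxy]propanedioate | CCN(CC)C(=O)c1ccc(OC)cc1OC(C(=O)OC)C(=O)OC
F2 | step 3 | methyl 1-[2-(diethylcarbamoyl)-5-methoxyphenoxy]-2,4-dioxo-6-pentylcyclohexane-1-carboxylate (mixture of diastereomers, racemic) | CCCCCC1CC(=O)CC(=O)C1(Oc1cc(OC)ccc1C(=O)N(CC)CC)C(=O)OC
F3 | step 4 | N,N-diethyl-2-(2,4-dihydroxy-6-pentylphenoxy)-4-methoxybenzamide | CCCCCc1cc(O)cc(O)c1Oc1cc(OC)ccc1C(=O)N(CC)CC
F4 | step 5 | N,N-diethyl-4-methoxy-2-[(triisopropylsilyl)oxy]benzamide | CCN(CC)C(=O)c1ccc(OC)cc1O[Si](C(C)C)(C(C)C)C(C)C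
F5 | step 5 | N,N-diethyl-2-hydroxy-4-methoxy-6-pentanoylbenzamide | CCCCC(=O)c1cc(OC)cc(O)c1C(=O)N(CC)CC
F6 | step 5 | N,N-diethyl-4-methoxy-2-(2-oxopropoxy)-6-pentanoylbenzamide | CCCCC(=O)c1cc(OC)cc(OCC(C)=O)c1C(=O)N(CC)CC
F7 | step 5 | N,N-diethyl-2-[(2,4-dioxo-6-pentylcyclohexyl)oxy]-4-methoxy-6-pentanoylbenzamide (mixture of diastereomers, racemic) | CCCCCC1CC(=O)CC(=O)C1Oc1cc(OC)cc(C(=O)CCCC)c1C(=O)N(CC)CC
F8 | step 5 | N,N-diethyl-2-(2,4-dihydroxy-6-pentylphenoxy)-4-methoxy-6-pentanoylbenzamide | CCCCCc1cc(O)cc(O)c1Oc1cc(OC)cc(C(=O)CCCC)c1C(=O)N(CC)CC
F9 | step 6 | N-{[2-(2,4-bis(tert-butyldimethylsilyloxy)-6-pentylphenoxy)-4-methoxy-6-pentanoylphenyl](methoxy)methylidene}-N-ethylethanaminium tetrafluoroborate | CCCCCc1cc(O[Si](C)(C)C(C)(C)C)cc(O[Si](C)(C)C(C)(C)C)c1Oc1cc(OC)cc(C(=O)CCCC)c1C(OC)=[N+](CC)CC.F[B-](F)(F)F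
F10 | step 6 | methyl 2-[2,4-bis(tert-butyldimethylsilyloxy)-6-pentylphenoxy]-4-methoxy-6-pentanoylbenzoate | CCCCCc1cc(O[Si](C)(C)C(C)(C)C)cc(O[Si](C)(C)C(C)(C)C)c1Oc1cc(OC)cc(C(=O)CCCC)c1C(=O)OC
A1 | alternative 1 | 2,4-bis(benzyloxy)-6-pentylphenol | CCCCCc1cc(OCc2ccccc2)cc(OCc2ccccc2)c1O
A2 | alternative 1 | methyl 2-bromo-4-methoxy-6-pentanoylbenzoate | CCCCC(=O)c1cc(OC)cc(Br)c1C(=O)OC
A3 | alternative 1 | methyl 2-[2,4-bis(benzyloxy)-6-pentylphenoxy]-4-methoxy-6-pentanoylbenzoate | CCCCCc1cc(OCc2ccccc2)cc(OCc2ccccc2)c1Oc1cc(OC)cc(C(=O)CCCC)c1C(=O)OC
A4 | alternative 2 | 3-hydroxy-5-pentylphenyl 2-hydroxy-4-methoxy-6-pentanoylbenzoate | CCCCCc1cc(O)cc(OC(=O)c2c(O)cc(OC)cc2C(=O)CCCC)c1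
A5 | alternative 2 | 8-hydroxy-3-methoxy-1-pentanoyl-6-pentyl-11H-dibenzo[b,e][1,4]dioxepin-11-one | CCCCC(=O)c1cc(OC)cc2Oc3c(CCCCC)cc(O)cc3OC(=O)c12
A6 | alternative 3 | N,N-diethyl-4-methoxy-2-[(4-oxo-2-pentylcyclobut-2-en-1-yl)oxy]benzamide (racemic) | CCCCCC1=CC(=O)C1Oc1cc(OC)ccc1C(=O)N(CC)CC
A7 | alternative 3 | N,N-diethyl-2-{2-hydroxy-6-pentyl-4-[(triisopropylsilyl)oxy]phenoxy}-4-methoxybenzamide | CCCCCc1cc(O[Si](C(C)C)(C(C)C)C(C)C)cc(O)c1Oc1cc(OC)ccc1C(=O)N(CC)CC
A8 | alternative 3 | (ethynyloxy)triisopropylsilane | C#CO[Si](C(C)C)(C(C)C)C(C)C
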